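Everything rests on making two adjacent bonds of ring B at once: the diaryl ether bond C1'–O and the C6'–Br bond, formed across the triple bond of a 3-borylbenzyne. The feature exploited is the run of three neighbouring carbons in ring B, C6'(Br), C1'(OAr) and C2'(OH): the C6' bromine lies meta to the hydroxyl, out of reach of phenol-directed bromination, whereas C3', C5' (ring B) and C2, C4 (ring A) are ortho or para to OH and are brominated last. The key-step precursor is 2-(pinacolboryl)-6-(trimethylsilyl)phenyl triflate, combined with potassium 2-methoxyphenoxide and C6F5Br; boron is the masked C2' hydroxyl.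

Key step: step 4

Remark: ring A is the ring that ends with two bromines (C1 OH, C6 ether oxygen); ring B is the ring that ends with three (C1' ether oxygen, C2' OH, C6' the bromine meta to OH).

Step 1
Reactants: 1 2,6-dibromophenol
Product: 4 2-bromo-6-(trimethylsilyl)phenol, via (2,6-dibromophenoxy)trimethylsilane 2 (not isolated), via lithium 2-bromo-6-(trimethylsilyl)phenoxide 3 (not isolated)
Conditions: HMDS, THF, reflux, then volatiles removed; n-BuLi (1.05 equiv), THF, −78 °C to rt; aq. NH4Cl
Reagents that add atoms: hexamethyldisilazane, C[Si](C)(C)N[Si](C)(C)C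
Why: O-silylation followed by Br/Li exchange at one of the two equivalent C–Br bonds triggers a 1,3 O-to-C silyl shift (retro-Brook rearrangement) driven by formation of the lithium phenoxide, which also disfavours a second exchange, and protonation should give the phenol.

Step 2
Reactants: 4 2-bromo-6-(trimethylsilyl)phenol; 5 2-isopropoxy-4,4,5,5-tetramethyl-1,3,2-dioxaborolane
Product: 8 2-(4,4,5,5-tetramethyl-1,3,2-dioxaborolan-2-yl)-6-(trimethylsilyl)phenol, via sodium 2-bromo-6-(trimethylsilyl)phenoxide 6 (not isolated), via sodium 2-lithio-6-(trimethylsilyl)phenoxide 7 (not isolated)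
Conditions: NaH (1.1 equiv), THF, 0 °C to rt; t-BuLi (2.1 equiv), −78 °C; then 5, −78 °C to rt; aq. NH4Cl
Reagents that add atoms: none
Why: Sodium hydride removes the phenolic proton irreversibly, t-BuLi should then effect an irreversible Br/Li exchange on the sodium phenoxide, and the aryllithium is trapped by the alkoxyborolane (lithiation–borylation), the aryl C–Si bond being inert to these conditions.

Step 3
Reactants: 8 2-(4,4,5,5-tetramethyl-1,3,2-dioxaborolan-2-yl)-6-(trimethylsilyl)phenol
Product: 9 2-(4,4,5,5-tetramethyl-1,3,2-dioxaborolan-2-yl)-6-(trimethylsilyl)phenyl trifluoromethanesulfonate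
Conditions: Tf2O, pyridine, CH2Cl2, 0 °C to rt
Reagents that add atoms: trifluoromethanesulfonic anhydride, O=S(=O)(OS(=O)(=O)C(F)(F)F)C(F)(F)F
Why: This is a standard O-sulfonylation of a phenol with triflic anhydride and pyridine, and neither the pinacol boronate nor the arylsilane should react with the electrophile at this temperature.

Step 4
Reactants: 9 2-(4,4,5,5-tetramethyl-1,3,2-dioxaborolan-2-yl)-6-(trimethylsilyl)phenyl trifluoromethanesulfonate; 10 guaiacol (2-methoxyphenol); 11 bromopentafluorobenzene
Product: 15 2-[3-bromo-2-(2-methoxyphenoxy)phenyl]-4,4,5,5-tetramethyl-1,3,2-dioxaborolane, via potassium 2-methoxyphenoxide 12 (not isolated), via 3-(pinacolboryl)benzyne 13 (not isolated), via aryl potassium adduct 14 (not isolated)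
Conditions: KH, THF, 0 °C to rt (10 into 12); then 9, 11 (3 equiv), KF, 18-crown-6, THF, 0 °C to rt; H2O quench
Reagents that add atoms: none
Why: Proposed new method: fluoride attacks silicon of 9 and triflate departs to give aryne 13; the electropositive boryl substituent makes the neighbouring aryne carbon the flatter and more electrophilic one, so phenoxide 12 should add there and leave the carbanion of 14 at the distal carbon, which then abstracts bromine from C6F5Br in a halophilic exchange. The closest known reactions are the ortho-selective addition of amines to 3-borylbenzynes, the fluoride-induced O-arylation of phenols with 2-silylaryl triflates and the three-component bromothiolation of arynes that uses C6F5Br as bromine donor. No ring is closed and no stereocentre is formed. Two selectivities are needed: oxygen attack at the aryne carbon next to C–B, which the σ-donating, small and planar boronate should secure, and bromine instead of proton capture by the aryl anion, which is secured by a phenoxide preformed with KH (the conjugate acid leaves as H2) in an aprotic ether with excess bromine donor. The boronate is carried through as the latent C2' hydroxyl, so the C6'/C1'/C2' triad of ring B is assembled without any metal-catalysed coupling next to an aryl bromide.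

Step 5
Reactants: 15 2-[3-bromo-2-(2-methoxyphenoxy)phenyl]-4,4,5,5-tetramethyl-1,3,2-dioxaborolane
Product: 16 3-bromo-2-(2-methoxyphenoxy)phenol
Conditions: 30% aq. H2O2, NaOH, THF, 0 °C to rt; aq. Na2S2O3, then dilute HCl
Reagents that add atoms: hydrogen peroxide, OO
Why: Alkaline peroxide oxidation of an arylboronic ester proceeds by 1,2-aryl shift from boron to oxygen at the same carbon and should leave the aryl bromide, the methyl ether and the diaryl ether untouched.

Step 6
Reactants: 16 3-bromo-2-(2-methoxyphenoxy)phenol
Product: 17 3-bromo-2-(2-hydroxyphenoxy)phenol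
Conditions: BBr3 (3 equiv), CH2Cl2, −78 °C to rt; H2O
Reagents that add atoms: none
Why: Boron tribromide cleaves the aryl methyl ether by Lewis acid complexation and attack of bromide on the methyl carbon, whereas the diaryl ether offers no sp3 carbon for attack and the aryl bromide is inert.

Step 7
Reactants: 17 3-bromo-2-(2-hydroxyphenoxy)phenol; 18 bromine
Product: 20 2,4-dibromo-6-(2,3,5-tribromo-6-hydroxyphenoxy)phenol (target), via 3,4-dibromo-2-(5-bromo-2-hydroxyphenoxy)phenol 19 (not isolated)
Conditions: Bu4NBr3 (2.0 equiv), CH2Cl2/MeOH, rt; then Br2 (2.1 equiv), rt; aq. Na2S2O3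
Reagents that add atoms: tetrabutylammonium tribromide, CCCC[N+](CCCC)(CCCC)CCCC.[Br-].BrBr
Why: Electrophilic aromatic bromination is steered by the two free hydroxyls as the strongest donors; the mild tribromide salt should first take the position para to each OH (C4 of ring A and C5' of ring B), and bromine then fills the one remaining ortho site of each ring (C2 and C3'), the other positions being meta to OH and deactivated once bromine is on the ring.

Compound list
1 | 2,6-dibromophenol | Oc1c(Br)cccc1Br | starting material
2 | (2,6-dibromophenoxy)trimethylsilane | C[Si](C)(C)Oc1c(Br)cccc1Br | intermediate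
3 | lithium 2-bromo-6-(trimethylsilyl)phenoxide | [Li+].[O-]c1c(Br)cccc1[Si](C)(C)C | intermediate
4 | 2-bromo-6-(trimethylsilyl)phenol | C[Si](C)(C)c1cccc(Br)c1O | intermediate
5 | 2-isopropoxy-4,4,5,5-tetramethyl-1,3,2-dioxaborolane | CC(C)OB1OC(C)(C)C(C)(C)O1 | starting material
6 | sodium 2-bromo-6-(trimethylsilyl)phenoxide | [Na+].[O-]c1c(Br)cccc1[Si](C)(C)C | intermediate
7 | sodium 2-lithio-6-(trimethylsilyl)phenoxide | [Na+].[O-]c1c([Li])cccc1[Si](C)(C)C | intermediate
8 | 2-(4,4,5,5-tetramethyl-1,3,2-dioxaborolan-2-yl)-6-(trimethylsilyl)phenol | CC1(C)OB(OC1(C)C)c1cccc([Si](C)(C)C)c1O | intermediate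
9 | 2-(4,4,5,5-tetramethyl-1,3,2-dioxaborolan-2-yl)-6-(trimethylsilyl)phenyl trifluoromethanesulfonate | CC1(C)OB(OC1(C)C)c1cccc([Si](C)(C)C)c1OS(=O)(=O)C(F)(F)F | intermediate
10 | guaiacol (2-methoxyphenol) | COc1ccccc1O | starting material
11 | bromopentafluorobenzene | Fc1c(F)c(F)c(Br)c(F)c1F | starting material
12 | potassium 2-methoxyphenoxide | [K+].COc1ccccc1[O-] | intermediate
13 | 3-(pinacolboryl)benzyne | CC1(C)OB(OC1(C)C)C1=CC=CC#C1 | intermediate
14 | aryl potassium adduct, [2-(2-methoxyphenoxy)-3-(pinacolboryl)phenyl]potassium | COc1ccccc1Oc1c([K])cccc1B1OC(C)(C)C(C)(C)O1 | intermediate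
15 | 2-[3-bromo-2-(2-methoxyphenoxy)phenyl]-4,4,5,5-tetramethyl-1,3,2-dioxaborolane | COc1ccccc1Oc1c(Br)cccc1B1OC(C)(C)C(C)(C)O1 | intermediate
16 | 3-bromo-2-(2-methoxyphenoxy)phenol | COc1ccccc1Oc1c(Br)cccc1O | intermediate
17 | 3-bromo-2-(2-hydroxyphenoxy)phenol | Oc1ccccc1Oc1c(Br)cccc1O | intermediate
18 | bromine | BrBr | starting material
19 | 3,4-dibromo-2-(5-bromo-2-hydroxyphenoxy)phenol | Oc1ccc(Br)cc1Oc1c(O)ccc(Br)c1Br | intermediate
20 | 2,4-dibromo-6-(2,3,5-tribromo-6-hydroxyphenoxy)phenol | Oc1c(Br)cc(Br)cc1Oc1c(O)c(Br)cc(Br)c1Br | target

Total step count: 7. Longest linear sequence: 7 steps (1 to 20 through steps 1 to 7); guaiacol 10 enters at step 4 without separate steps.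

Steps most likely to fail

Step 4 is the main risk. The phenoxide may add at the distal aryne carbon. The aryl anion may capture a proton instead of bromine. The phenoxide may be consumed by nucleophilic aromatic substitution on the bromine donor before the aryne is released, and fluoride may bind to boron and hold back aryne release. The fallback uses known chemistry and sets out from guaiacol 10. SNAr on commercial 3-bromo-2-fluorobenzaldehyde (O=Cc1cccc(Br)c1F; K2CO3, DMF, 100 °C) should give 3-bromo-2-(2-methoxyphenoxy)benzaldehyde F1. Baeyer–Villiger (Dakin-type) oxidation with mCPBA in CH2Cl2 should convert it into 3-bromo-2-(2-methoxyphenoxy)phenyl formate F2. Methanolysis (K2CO3, MeOH, rt) then returns to the route at phenol 16, so steps 1 to 5 are replaced.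

Step 7 may lose site selectivity in its second stage on ring A, where the ether oxygen (directing to C3) competes with the hydroxyl (directing to C2) for the last bromine, or may over-brominate once the four activated sites are filled. A first bromine that enters ortho instead of para is harmless, since both sites are filled in the end. The fallback treats the two rings one after the other, with the methyl ether as a switch, and sets out from 16. Br2 (2 equiv, NaOAc, AcOH, 10 °C) should brominate only the ring that carries the free hydroxyl and give 3,4,6-tribromo-2-(2-methoxyphenoxy)phenol F3. BBr3 (CH2Cl2, −78 °C to rt) then frees the second hydroxyl to give 3,4,6-tribromo-2-(2-hydroxyphenoxy)phenol F4, whose tribrominated ring has no open ortho or para site left. Br2 (2 equiv, NaOAc, AcOH, rt) then brominates the newly freed phenol ring at C4 and C2 and arrives at 20.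

Step 2 may suffer incomplete bromine–lithium exchange on the aggregated phenoxide, or proton capture by the aryllithium before it meets the borate. The fallback replaces the organolithium by catalysis and sets out from 4. A Miyaura borylation with bis(pinacolato)diboron, PdCl2(dppf) [dichloro(1,1'-bis(diphenylphosphino)ferrocene)palladium, a divalent palladium precatalyst reduced in the flask to zerovalent palladium, which inserts into the C–Br bond] and KOAc in dioxane at 90 °C should give 8 directly. No new compound lies on this path.

Further compounds
F1 | step 4 | 3-bromo-2-(2-methoxyphenoxy)benzaldehyde | COc1ccccc1Oc1c(Br)cccc1C=O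
F2 | step 4 | 3-bromo-2-(2-methoxyphenoxy)phenyl formate | COc1ccccc1Oc1c(Br)cccc1OC=O
F3 | step 7 | 3,4,6-tribromo-2-(2-methoxyphenoxy)phenol | COc1ccccc1Oc1c(O)c(Br)cc(Br)c1Br
F4 | step 7 | 3,4,6-tribromo-2-(2-hydroxyphenoxy)phenol | Oc1ccccc1Oc1c(O)c(Br)cc(Br)c1Br
F0 | step 2 | none | none
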